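**Plan** (chromene numbering: O1, C2, C3, C4, C4a, C5–C8, C8a)

- Cuts, in order: the two quinone C=O groups back to an 8-allyloxy-6-methoxy-2H-chromene (C5 oxygen by Teuber oxidation); then O1–C2 and C4a–C8a together, which opens both rings to a dienylcyclobutenone; then the diene single bond (vinyl iodide plus stannylvinylcyclobutenone); last the cyclohexene (Diels–Alder).
- Enabling feature: C8a carries the pyran oxygen, C6 (para to it) the methoxy group and C4a the C4=C3–C2 chain. This is the imprint of a 4-methoxy-4-dienylcyclobutenone whose carbonyl becomes C8a–O1. The pyran ring O1–C2(Me)(R)–C3=C4 is a cyclised 2-(3-methoxyalk-1-enyl)phenol.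
- Forward ring order: cyclohexene (step 1); then in step 11 the benzo ring (4π opening, 6π closure, C4a–C8a) and directly after it the pyran ring (ionisation at C2, 6-endo C–O closure); then the quinone.
- Helpers: the four-membered ring (cleaved in step 11), the tertiary methoxy group at the future C2 (leaves in step 11), the allyl group on O8 (removed in step 12). A carbonyl transposition on the squarate-derived ring makes the future C7 a CH.
- Stereochemistry: both ring stereocentres come from a catalytic asymmetric endo Diels–Alder reaction. C2 comes from the chiral phosphoramide ion pair of step 11. All other stereocentres are transient.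

Key step: step 11

Remark: the sense of asymmetric induction in steps 1 and 11 is assigned by analogy with the closest known cases; if either proves opposite, the mirror-image catalyst is to be used.

**Step 1**
Reactants: 1 (3E)-3-methylpenta-1,3-diene (commercial E/Z mixture in excess; only the E isomer reacts); 2 methacrolein
Product: 3 (1R,2S)-1,2,3-trimethylcyclohex-3-ene-1-carbaldehyde
Conditions: (R)-3,3-diphenyl-1-(o-tolyl)tetrahydropyrrolo[1,2-c][1,3,2]oxazaborole·HNTf2 (10 mol %), CH2Cl2, −78 → −40 °C
Reagents that add atoms: none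
Why: Catalytic enantioselective Diels–Alder reaction: the protonated oxazaborolidine binds the s-trans enal and blocks one face, the methyl-bearing diene terminus bonds to the formyl-bearing carbon (ortho orientation, the terminal methyl outweighing the internal one) and the formyl group adds endo, which should set the quaternary centre and place the C2 methyl cis to CHO.

**Step 2**
Reactants: 3 (1R,2S)-1,2,3-trimethylcyclohex-3-ene-1-carbaldehyde; 4 diethyl (2-oxopropyl)phosphonate
Product: 5 (3E)-4-[(1S,2S)-1,2,3-trimethylcyclohex-3-en-1-yl]but-3-en-2-one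
Conditions: NaH, THF, 0 → 50 °C
Reagents that add atoms: none
Why: Horner–Wadsworth–Emmons olefination of the non-enolisable aldehyde with the stabilised phosphonate anion should give the E enone and cannot disturb the ring stereocentres.

**Step 3**
Reactants: 5 (3E)-4-[(1S,2S)-1,2,3-trimethylcyclohex-3-en-1-yl]but-3-en-2-one
Product: 7 4-[(1S,2R)-1,2,3-trimethylcyclohex-3-en-1-yl]butan-2-one, via triethylsilyl enol ether 6 (not isolated)
Conditions: Et3SiH, RhCl(PPh3)3 (2 mol %, monovalent rhodium), toluene, 60 °C; then K2CO3, MeOH, rt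
Reagents that add atoms: none
Why: Rhodium-catalysed 1,4-hydrosilylation of the enone with a monohydrosilane followed by methanolysis of the silyl enol ether (a conjugate reduction) should saturate only the conjugated alkene and leave the trisubstituted ring alkene.

**Step 4**
Reactants: 7 4-[(1S,2R)-1,2,3-trimethylcyclohex-3-en-1-yl]butan-2-one; 8 ethynyltrimethylsilane
Product: 11 3-methoxy-3-methyl-5-[(1S,2R)-1,2,3-trimethylcyclohex-3-en-1-yl]pent-1-yne (both C3 epimers), via lithium alkoxide 9 (not isolated), via silylated methyl ether 10 (not isolated)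
Conditions: 8, n-BuLi, THF, −78 °C; 7; MeOTf, −78 °C → rt; then K2CO3, MeOH, rt
Reagents that add atoms: methyl trifluoromethanesulfonate, COS(=O)(=O)C(F)(F)F
Why: 1,2-Addition of the lithium acetylide to the methyl ketone, O-methylation of the tertiary lithium alkoxide by methyl triflate and base-mediated C-desilylation should give the tertiary propargylic methyl ether, whose new stereocentre forms unselectively and is erased in step 11.

**Step 5**
Reactants: 11 3-methoxy-3-methyl-5-[(1S,2R)-1,2,3-trimethylcyclohex-3-en-1-yl]pent-1-yne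
Product: 13 (1E)-1-iodo-3-methoxy-3-methyl-5-[(1S,2R)-1,2,3-trimethylcyclohex-3-en-1-yl]pent-1-ene (both C3 epimers), via alkenylzirconocene chloride 12 (not isolated)
Conditions: Cp2Zr(H)Cl, THF, rt; then I2, 0 °C
Reagents that add atoms: iodine, II
Why: Hydrozirconation (syn addition with zirconium at the terminal carbon) and iodinolysis with retention should give the E vinyl iodide without touching the trisubstituted alkene or the ether.

**Step 6**
Reactants: 14 squaric acid; 15 prop-2-en-1-ol (two molecules are consumed per molecule of 14; used in excess)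
Product: 16 3,4-bis(prop-2-en-1-yloxy)cyclobut-3-ene-1,2-dione (diallyl squarate)
Conditions: 15 (excess), toluene, reflux, Dean–Stark trap
Reagents that add atoms: prop-2-en-1-ol (second equivalent), C=CCO
Why: Self-catalysed azeotropic esterification (squaric acid is a strong vinylogous carboxylic acid) should convert both acidic hydroxyl groups, one molecule of the alcohol each with removal of two molecules of water, into the diester; the allyl groups are chosen because one of them must later be removed under neutral conditions.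

**Step 7**
Reactants: 16 diallyl squarate; 17 (E)-1,2-bis(tributylstannyl)ethene
Product: 20 4-methoxy-2,3-bis(prop-2-en-1-yloxy)-4-[(E)-2-(tributylstannyl)ethenyl]cyclobut-2-en-1-one (racemic), via stannylvinyllithium 18 (not isolated), via lithium alkoxide 19 (not isolated)
Conditions: 17, n-BuLi, THF, −78 °C; 16, −78 °C; MeOTf, −78 → 0 °C
Reagents that add atoms: methyl trifluoromethanesulfonate, COS(=O)(=O)C(F)(F)F
Why: Tin–lithium exchange on the distannane gives the E stannylvinyllithium, whose 1,2-addition to one of the two equivalent carbonyl groups of the squarate and O-methylation of the alkoxide with methyl triflate should give the 4-methoxycyclobutenone.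

**Step 8**
Reactants: 20 4-methoxy-2,3-bis(prop-2-en-1-yloxy)-4-[(E)-2-(tributylstannyl)ethenyl]cyclobut-2-en-1-one
Product: 21 4-methoxy-2,3-bis(prop-2-en-1-yloxy)-4-[(E)-2-(tributylstannyl)ethenyl]cyclobut-2-en-1-ol (mixture of diastereomers)
Conditions: i-Bu2AlH, toluene, −78 °C; aq. KNaC4H4O6 (potassium sodium tartrate)
Reagents that add atoms: none
Why: 1,2-Reduction of the vinylogous ester carbonyl group by the aluminium hydride (first half of a Stork–Danheiser transposition) should give the cyclobutenol while the vinylstannane and the allyl enol ethers are inert to the reagent at low temperature.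

**Step 9**
Reactants: 21 4-methoxy-2,3-bis(prop-2-en-1-yloxy)-4-[(E)-2-(tributylstannyl)ethenyl]cyclobut-2-en-1-ol
Product: 23 4-methoxy-2-(prop-2-en-1-yloxy)-4-[(E)-2-(tributylstannyl)ethenyl]cyclobut-2-en-1-one (racemic), via trifluoroacetate 22 (not isolated)
Conditions: (CF3CO)2O, 2,6-lutidine, CH2Cl2, −78 → 0 °C; then aq. NaHCO3
Reagents that add atoms: water, O
Why: Stork–Danheiser-type carbonyl transposition: only the free hydroxyl is activated under the buffered conditions, the trifluoroacetate ionises to an alkoxy-stabilised cyclobutenyl cation, and hydrolysis at the alkoxy-bearing terminus next to the quaternary carbon should give the 2-allyloxy enone in which C3 is a CH (the future C7–H).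

**Step 10**
Reactants: 13 (1E)-1-iodo-3-methoxy-3-methyl-5-[(1S,2R)-1,2,3-trimethylcyclohex-3-en-1-yl]pent-1-ene; 23 4-methoxy-2-(prop-2-en-1-yloxy)-4-[(E)-2-(tributylstannyl)ethenyl]cyclobut-2-en-1-one
Product: 24 4-methoxy-4-{(1E,3E)-5-methoxy-5-methyl-7-[(1S,2R)-1,2,3-trimethylcyclohex-3-en-1-yl]hepta-1,3-dien-1-yl}-2-(prop-2-en-1-yloxy)cyclobut-2-en-1-one (mixture of diastereomers)
Conditions: Cu(O2C-C4H3S) (copper thiophene-2-carboxylate, monovalent copper, 1.5 equiv), NMP, 0 °C → rt
Reagents that add atoms: none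
Why: Copper carboxylate-mediated Stille-type coupling of the vinyl iodide with the vinylstannane runs at or below room temperature without palladium, so the allyl enol ether and the thermally labile cyclobutenone should survive and both alkene geometries are retained.

**Step 11**
Reactants: 24 4-methoxy-4-{(1E,3E)-5-methoxy-5-methyl-7-[(1S,2R)-1,2,3-trimethylcyclohex-3-en-1-yl]hepta-1,3-dien-1-yl}-2-(prop-2-en-1-yloxy)cyclobut-2-en-1-one
Product: 29 (2S)-6-methoxy-2-methyl-8-(prop-2-en-1-yloxy)-2-{2-[(1S,2R)-1,2,3-trimethylcyclohex-3-en-1-yl]ethyl}-2H-chromene, via dienylketene 25 (not isolated), via cyclohexadienone 26 (not isolated), via phenol 27 (not isolated), via ion-paired allyl cation 28 (not isolated)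
Conditions: toluene (0.02 M), 100 °C; then −50 °C, (R)-3,3'-bis(2,4,6-triisopropylphenyl)-1,1'-binaphthyl-2,2'-diyl N-triflylphosphoramide (10 mol %), 5 Å molecular sieves, −50 → −20 °C
Reagents that add atoms: none
Why: Proposed new method: on heating, the cyclobutenone opens by conrotatory 4π ring opening with the 4-methoxy group turning outward, the dienylketene 25 closes at once by disrotatory 6π electrocyclisation between the ketene carbon (C8a) and the far carbon of the proximal alkene (C4a) to give the six-membered carbocycle 26, and enolisation gives phenol 27; the closest known reaction type is the thermal ring expansion of 4-alkenyl-4-alkoxycyclobutenones to hydroquinone ethers. At low temperature the chiral N-triflylphosphoramide then ionises the tertiary allylic methyl ether of both epimers of 27 to a single allyl cation (the O-protonated vinyl o-quinone methide 28) held as a contact ion pair, and the phenol oxygen closes on the tertiary terminus C2 in a 6-endo mode (an oxa-6π closure of the protonated quinone methide), which forms the pyran ring and leaves the C3=C4 alkene; the closest known reaction type is the chiral phosphoramide-catalysed intramolecular allylic substitution of 2-(3-hydroxyalk-1-enyl)phenols to 2,2-disubstituted 2H-chromenes, which has not been shown for a terminus with two alkyl groups or in one flask with a ring expansion. C2 is the only new stereocentre and is to be controlled by the catalyst, whose anion is hydrogen-bonded to the phenol and paired with the cation and so selects the helical sense of the closing six-atom array; the remote ring stereocentres are not expected to contribute. The step needs (a) the dienyl group cis to the ketene, secured by the outward-rotating methoxy group, (b) 6π and not 8π closure, secured by the E geometry of the proximal alkene, (c) no closure before the catalyst is added, secured by placing the leaving group on the tertiary carbon remote from the phenol so that uncatalysed loss of methanol to an o-quinone methide should be slow at the temperature of the ring expansion, and (d) E to Z isomerisation within the cation, which its benzylic resonance form allows.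

**Step 12**
Reactants: 29 (2S)-6-methoxy-2-methyl-8-(prop-2-en-1-yloxy)-2-{2-[(1S,2R)-1,2,3-trimethylcyclohex-3-en-1-yl]ethyl}-2H-chromene
Product: 30 (2S)-6-methoxy-2-methyl-2-{2-[(1S,2R)-1,2,3-trimethylcyclohex-3-en-1-yl]ethyl}-2H-chromen-8-ol
Conditions: Pd(PPh3)4 (5 mol %, zerovalent palladium), morpholine, THF, rt
Reagents that add atoms: none
Why: Tsuji–Trost deallylation: zerovalent palladium ionises the primary allyl aryl ether and morpholine traps the allyl cation equivalent, under neutral conditions that should leave the hindered cyclic tertiary allylic ether at C2 and hence its configuration untouched.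

**Step 13**
Reactants: 30 (2S)-6-methoxy-2-methyl-2-{2-[(1S,2R)-1,2,3-trimethylcyclohex-3-en-1-yl]ethyl}-2H-chromen-8-ol
Product: 31 (2S)-6-methoxy-2-methyl-2-{2-[(1S,2R)-1,2,3-trimethylcyclohex-3-en-1-yl]ethyl}-2H-chromene-5,8-dione
Conditions: (KSO3)2NO, KH2PO4, acetone/H2O, 0 °C → rt
Reagents that add atoms: potassium nitrosodisulfonate, [K+].[K+].[O]N(S(=O)(=O)[O-])S(=O)(=O)[O-]
Why: Teuber oxidation: the nitrosodisulfonate radical oxidises the phenol and delivers oxygen to the free para position C5, which should give the 5,8-quinone with the methoxy group at C6 and no change at C2.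

**Compound list**

1 | (3E)-3-methylpenta-1,3-diene | C=C/C(C)=C/C | starting material
2 | methacrolein | CC(=C)C=O | starting material
3 | (1R,2S)-1,2,3-trimethylcyclohex-3-ene-1-carbaldehyde | O=C[C@]1(C)CCC=C(C)[C@@H]1C | intermediate
4 | diethyl (2-oxopropyl)phosphonate | CCOP(=O)(CC(C)=O)OCC | starting material
5 | (3E)-4-[(1S,2S)-1,2,3-trimethylcyclohex-3-en-1-yl]but-3-en-2-one | CC(=O)/C=C/[C@]1(C)CCC=C(C)[C@@H]1C | intermediate
6 | triethyl({4-[(1S,2R)-1,2,3-trimethylcyclohex-3-en-1-yl]but-2-en-2-yl}oxy)silane (E/Z mixture) | CC[Si](CC)(CC)OC(C)=CC[C@]1(C)CCC=C(C)[C@@H]1C | intermediate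
7 | 4-[(1S,2R)-1,2,3-trimethylcyclohex-3-en-1-yl]butan-2-one | CC(=O)CC[C@]1(C)CCC=C(C)[C@@H]1C | intermediate
8 | ethynyltrimethylsilane | C#C[Si](C)(C)C | starting material
9 | lithium 3-methyl-5-[(1S,2R)-1,2,3-trimethylcyclohex-3-en-1-yl]-1-(trimethylsilyl)pent-1-yn-3-olate (both C3 epimers) | [Li]OC(C)(C#C[Si](C)(C)C)CC[C@]1(C)CCC=C(C)[C@@H]1C | intermediate
10 | {3-methoxy-3-methyl-5-[(1S,2R)-1,2,3-trimethylcyclohex-3-en-1-yl]pent-1-yn-1-yl}trimethylsilane (both C3 epimers) | COC(C)(C#C[Si](C)(C)C)CC[C@]1(C)CCC=C(C)[C@@H]1C | intermediate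
11 | 3-methoxy-3-methyl-5-[(1S,2R)-1,2,3-trimethylcyclohex-3-en-1-yl]pent-1-yne (both C3 epimers) | C#CC(C)(OC)CC[C@]1(C)CCC=C(C)[C@@H]1C | intermediate
12 | chlorobis(cyclopentadienyl){(1E)-3-methoxy-3-methyl-5-[(1S,2R)-1,2,3-trimethylcyclohex-3-en-1-yl]pent-1-en-1-yl}zirconium | Cl[Zr](/C=C/C(C)(OC)CC[C@]1(C)CCC=C(C)[C@@H]1C)(C2C=CC=C2)C2C=CC=C2 | intermediate
13 | (1E)-1-iodo-3-methoxy-3-methyl-5-[(1S,2R)-1,2,3-trimethylcyclohex-3-en-1-yl]pent-1-ene (both C3 epimers) | I/C=C/C(C)(OC)CC[C@]1(C)CCC=C(C)[C@@H]1C | intermediate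
14 | squaric acid | OC1=C(O)C(=O)C1=O | starting material
15 | prop-2-en-1-ol | C=CCO | starting material
16 | 3,4-bis(prop-2-en-1-yloxy)cyclobut-3-ene-1,2-dione | C=CCOC1=C(OCC=C)C(=O)C1=O | intermediate
17 | (E)-1,2-bis(tributylstannyl)ethene | CCCC[Sn](CCCC)(CCCC)/C=C/[Sn](CCCC)(CCCC)CCCC | starting material
18 | (E)-2-(tributylstannyl)ethenyllithium | [Li]/C=C/[Sn](CCCC)(CCCC)CCCC | intermediate
19 | lithium 4-oxo-2,3-bis(prop-2-en-1-yloxy)-1-[(E)-2-(tributylstannyl)ethenyl]cyclobut-2-en-1-olate (racemic) | [Li]OC1(/C=C/[Sn](CCCC)(CCCC)CCCC)C(=O)C(OCC=C)=C1OCC=C | intermediate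
20 | 4-methoxy-2,3-bis(prop-2-en-1-yloxy)-4-[(E)-2-(tributylstannyl)ethenyl]cyclobut-2-en-1-one (racemic) | COC1(/C=C/[Sn](CCCC)(CCCC)CCCC)C(=O)C(OCC=C)=C1OCC=C | intermediate
21 | 4-methoxy-2,3-bis(prop-2-en-1-yloxy)-4-[(E)-2-(tributylstannyl)ethenyl]cyclobut-2-en-1-ol (mixture of diastereomers) | COC1(/C=C/[Sn](CCCC)(CCCC)CCCC)C(O)C(OCC=C)=C1OCC=C | intermediate
22 | 4-methoxy-2,3-bis(prop-2-en-1-yloxy)-4-[(E)-2-(tributylstannyl)ethenyl]cyclobut-2-en-1-yl trifluoroacetate | COC1(/C=C/[Sn](CCCC)(CCCC)CCCC)C(OC(=O)C(F)(F)F)C(OCC=C)=C1OCC=C | intermediate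
23 | 4-methoxy-2-(prop-2-en-1-yloxy)-4-[(E)-2-(tributylstannyl)ethenyl]cyclobut-2-en-1-one (racemic) | COC1(/C=C/[Sn](CCCC)(CCCC)CCCC)C=C(OCC=C)C1=O | intermediate
24 | 4-methoxy-4-{(1E,3E)-5-methoxy-5-methyl-7-[(1S,2R)-1,2,3-trimethylcyclohex-3-en-1-yl]hepta-1,3-dien-1-yl}-2-(prop-2-en-1-yloxy)cyclobut-2-en-1-one (mixture of diastereomers) | COC1(/C=C/C=C/C(C)(OC)CC[C@]2(C)CCC=C(C)[C@@H]2C)C=C(OCC=C)C1=O | intermediate
25 | dienylketene: 4,9-dimethoxy-9-methyl-2-(prop-2-en-1-yloxy)-11-[(1S,2R)-1,2,3-trimethylcyclohex-3-en-1-yl]undeca-1,3,5,7-tetraen-1-one (methoxy outward, dienyl cis to the ketene) | O=C=C(OCC=C)/C=C(/OC)\C=C\C=C\C(C)(OC)CC[C@]1(C)CCC=C(C)[C@@H]1C | intermediate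
26 | 4-methoxy-6-{(1E)-3-methoxy-3-methyl-5-[(1S,2R)-1,2,3-trimethylcyclohex-3-en-1-yl]pent-1-en-1-yl}-2-(prop-2-en-1-yloxy)cyclohexa-2,4-dien-1-one | O=C1C(OCC=C)=CC(OC)=CC1/C=C/C(C)(OC)CC[C@]2(C)CCC=C(C)[C@@H]2C | intermediate
27 | 4-methoxy-2-{(1E)-3-methoxy-3-methyl-5-[(1S,2R)-1,2,3-trimethylcyclohex-3-en-1-yl]pent-1-en-1-yl}-6-(prop-2-en-1-yloxy)phenol (both epimers at the methoxy-bearing carbon) | COc1cc(OCC=C)c(O)c(c1)/C=C/C(C)(OC)CC[C@]2(C)CCC=C(C)[C@@H]2C | intermediate
28 | 1-(2-hydroxy-5-methoxy-3-(prop-2-en-1-yloxy)phenyl)-3-methyl-5-[(1R,2R)-1,2,3-trimethylcyclohex-3-en-1-yl]pent-1-en-3-ylium (O-protonated vinyl o-quinone methide; counter-ion is the phosphoramide anion of the catalyst) | COc1cc(OCC=C)c(O)c(c1)C=C[C+](C)CC[C@]2(C)CCC=C(C)[C@@H]2C | intermediate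
29 | (2S)-6-methoxy-2-methyl-8-(prop-2-en-1-yloxy)-2-{2-[(1S,2R)-1,2,3-trimethylcyclohex-3-en-1-yl]ethyl}-2H-chromene | COc1cc(OCC=C)c2c(c1)C=C[C@](C)(CC[C@]3(C)CCC=C(C)[C@@H]3C)O2 | intermediate
30 | (2S)-6-methoxy-2-methyl-2-{2-[(1S,2R)-1,2,3-trimethylcyclohex-3-en-1-yl]ethyl}-2H-chromen-8-ol | COc1cc(O)c2c(c1)C=C[C@](C)(CC[C@]3(C)CCC=C(C)[C@@H]3C)O2 | intermediate
31 | (2S)-6-methoxy-2-methyl-2-{2-[(1S,2R)-1,2,3-trimethylcyclohex-3-en-1-yl]ethyl}-2H-chromene-5,8-dione | COC1=CC(=O)C2=C(C=C[C@](C)(CC[C@]3(C)CCC=C(C)[C@@H]3C)O2)C1=O | target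

**Step count and risks**

Total steps: 13. Longest linear sequence: 9 (steps 1–5, 10–13); the squarate branch (steps 6–9) joins at step 10.

Steps most likely to fail:

1. Step 11 (proposed new method). Catalyst control at C2 may be lost: through uncatalysed closure during the thermal stage, through weak discrimination between the two helical closing modes of a cation whose terminus carries two alkyl groups, or through acid-induced migration of the ring alkene. Fallback (known chemistry), setting out from 24 and coming back at 29: the same thermal ring expansion gives 27, and an achiral acid (diphenyl phosphate, CH2Cl2, 0 °C) closes the ring without facial bias to 29 and its C2 epimer, (2R)-6-methoxy-2-methyl-8-(prop-2-en-1-yloxy)-2-{2-[(1S,2R)-1,2,3-trimethylcyclohex-3-en-1-yl]ethyl}-2H-chromene F1. The two are diastereomers and are to be separated by preparative HPLC on a polysaccharide chiral stationary phase. F1 should be recyclable by re-exposure to the same acid, which re-forms the cation.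

2. Step 1. Facial selectivity may be poor, exo addition may compete, and the 1,2-disubstituted diene may add in the alternative (meta) orientation. Fallback, setting out from 1 and 2 and coming back at 3: cycloaddition promoted by EtAlCl2 (CH2Cl2, −78 °C) should give the racemic endo adduct, that is 3 together with its enantiomer (1S,2R)-1,2,3-trimethylcyclohex-3-ene-1-carbaldehyde F2. Condensation with (1R,2R)-N,N'-dimethyl-1,2-diphenylethane-1,2-diamine (4 Å molecular sieves, CH2Cl2) gives the diastereomeric aminals (4R,5R)-1,3-dimethyl-4,5-diphenyl-2-[(1R,2S)-1,2,3-trimethylcyclohex-3-en-1-yl]imidazolidine F3 (from 3) and (4R,5R)-1,3-dimethyl-4,5-diphenyl-2-[(1S,2R)-1,2,3-trimethylcyclohex-3-en-1-yl]imidazolidine F4 (from F2), which are separated by chromatography. Hydrolysis of F3 (dilute aqueous HCl, Et2O, 0 °C) returns 3.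

3. Step 10. Protodestannylation or homocoupling of the stannane, or copper-induced decomposition of the strained enone, may outrun the cross-coupling. Fallback, setting out from 13 (with 17 and 16) and coming back at 24: the union is moved to an organolithium addition. Stille coupling of 13 with excess 17 (Pd2(dba)3, zerovalent palladium, AsPh3, NMP, rt) gives tributyl{(1E,3E)-5-methoxy-5-methyl-7-[(1S,2R)-1,2,3-trimethylcyclohex-3-en-1-yl]hepta-1,3-dien-1-yl}stannane F5. Tin–lithium exchange (MeLi, THF, −78 °C), addition to 16 and MeOTf give 4-methoxy-4-{(1E,3E)-5-methoxy-5-methyl-7-[(1S,2R)-1,2,3-trimethylcyclohex-3-en-1-yl]hepta-1,3-dien-1-yl}-2,3-bis(prop-2-en-1-yloxy)cyclobut-2-en-1-one F6. Reduction with i-Bu2AlH gives 4-methoxy-4-{(1E,3E)-5-methoxy-5-methyl-7-[(1S,2R)-1,2,3-trimethylcyclohex-3-en-1-yl]hepta-1,3-dien-1-yl}-2,3-bis(prop-2-en-1-yloxy)cyclobut-2-en-1-ol F7. Treatment with (CF3CO)2O and 2,6-lutidine, then aqueous NaHCO3, as in step 9, gives 24.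

**Further compounds**

F1 | step 11 | (2R)-6-methoxy-2-methyl-8-(prop-2-en-1-yloxy)-2-{2-[(1S,2R)-1,2,3-trimethylcyclohex-3-en-1-yl]ethyl}-2H-chromene | COc1cc(OCC=C)c2c(c1)C=C[C@@](C)(CC[C@]3(C)CCC=C(C)[C@@H]3C)O2
F2 | step 1 | (1S,2R)-1,2,3-trimethylcyclohex-3-ene-1-carbaldehyde | O=C[C@@]1(C)CCC=C(C)[C@H]1C
F3 | step 1 | (4R,5R)-1,3-dimethyl-4,5-diphenyl-2-[(1R,2S)-1,2,3-trimethylcyclohex-3-en-1-yl]imidazolidine | CN1[C@H](c2ccccc2)[C@@H](c2ccccc2)N(C)C1[C@]3(C)CCC=C(C)[C@@H]3C
F4 | step 1 | (4R,5R)-1,3-dimethyl-4,5-diphenyl-2-[(1S,2R)-1,2,3-trimethylcyclohex-3-en-1-yl]imidazolidine | CN1[C@H](c2ccccc2)[C@@H](c2ccccc2)N(C)C1[C@@]3(C)CCC=C(C)[C@H]3C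
F5 | step 10 | tributyl{(1E,3E)-5-methoxy-5-methyl-7-[(1S,2R)-1,2,3-trimethylcyclohex-3-en-1-yl]hepta-1,3-dien-1-yl}stannane | CCCC[Sn](CCCC)(CCCC)/C=C/C=C/C(C)(OC)CC[C@]1(C)CCC=C(C)[C@@H]1C
F6 | step 10 | 4-methoxy-4-{(1E,3E)-5-methoxy-5-methyl-7-[(1S,2R)-1,2,3-trimethylcyclohex-3-en-1-yl]hepta-1,3-dien-1-yl}-2,3-bis(prop-2-en-1-yloxy)cyclobut-2-en-1-one | COC1(/C=C/C=C/C(C)(OC)CC[C@]2(C)CCC=C(C)[C@@H]2C)C(=O)C(OCC=C)=C1OCC=C
F7 | step 10 | 4-methoxy-4-{(1E,3E)-5-methoxy-5-methyl-7-[(1S,2R)-1,2,3-trimethylcyclohex-3-en-1-yl]hepta-1,3-dien-1-yl}-2,3-bis(prop-2-en-1-yloxy)cyclobut-2-en-1-ol | COC1(/C=C/C=C/C(C)(OC)CC[C@]2(C)CCC=C(C)[C@@H]2C)C(O)C(OCC=C)=C1OCC=C
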